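## Structural features

The target 30 is built from two 5,7-dihydroxy-4'-methoxyflavone units. Rings A and C with the anisyl ring B on C2 form the first. Rings D and F with ring E as the 2-aryl group form the second, whose positions are written C2'' to C8a''. The halves are joined only by the aryl–aryl bond from C8 of ring A to E2. E2 is the ring E carbon next to E1, which carries C2'' of pyranone ring F. The ring E methoxy group sits on E4, para to E1 and meta to E2.

There is no stereocentre, so no neighbouring stereocentres have to be related. The single stereochemical element is the C8–E2 axis, flanked by the C7 oxygen, the C8a oxygen and the ring F substituent on E1, and its sense is not defined.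

The fragile features are the four phenols (two chelated to the C4 and C4'' carbonyls), the two aryl methyl ethers that must survive every dealkylation, and the two pyranones, which strong hydroxide can open at C2.

The real difficulty is the crowded C8–E2 bond and its placement. C6 and C8 of a 5,7-dioxygenated ring A are electronically almost alike, and of the two oxygens beside the aryl group only the one on C8a may become O1 of ring C.

The key step exploits the fact that ring A is a 1,3,5-trioxygenated benzene with ring E on C8, between the C7 and C8a oxygens, and hydrogen on C6 and C4a. A four-carbon vinylketene carrying the C5 oxygen and a two-carbon oxygenated arylalkyne assemble exactly this pattern. The three oxygens then emerge as a free phenol (C8a), a silyl ether (C7) and an alkyl ether (C5).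

## Logic of the disconnections

**30 from 29.**
- Cut: four O–alkyl bonds, namely the benzyl ethers on O7, O5'' and O7'' and the ethyl ether on O5.
- Reason: all phenols stay masked until rings C and F exist, and one boron Lewis acid can address all four masks.
- Gain: a single closing operation.
- Demand: the ethyl group must leave through chelation to the C4 carbonyl while the two remote methyl ethers stay untouched.

**29 from 27, and 27 from 24 and 26.**
- Cut: O1''–C2'' of ring F (with an oxidation-level change), then the C2''–C3'' enone bond.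
- Reason: E1 then needs only a one-carbon aldehyde, and ring D arrives complete with C3'' and C4''.
- Gain: the target splits into two fragments of similar size.
- Demand: O7 must carry a group stable to hydroxide and to hot HI. A free O7 phenol lies six atoms from the enone carbon C2'' and would add to it. Ring C also has to tolerate the base.

**26 from 25.**
- Cut: two O–benzyl bonds.
- Reason: the ring D phenols are masked with the same group used on O7, and the chelated hydroxyl stays free as the future O1''.
- Gain: a commercial ketone.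
- Demand: alkylation must stop before the hydrogen-bonded hydroxyl reacts.

**24 from 23, and 23 from 22.**
- Cut: no skeletal bond. The aldehyde returns to its dioxolane and the O7 benzyl group is exchanged for the silyl group delivered by the ring synthesis.
- Reason: a 7-silyloxyflavone is a vinylogous silyl ester and would not survive hydroxide.
- Gain: the exchange takes place when O7 is the only oxygen that can be freed, so it is unambiguous.
- Demand: the fluoride step must leave the acetal intact, and the acid step comes only after the first aldehyde has been consumed.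

**22 from 20, 20 from 19, 19 from 16 and 17.**
- Cut: O1–C2 of ring C, then C3–C4.
- Reason: C2, C3 and ring B come in together as an arylacetylene, under basic or neutral conditions throughout.
- Gain: eleven atoms are removed in one bond.
- Demand: closure must be 6-endo and not 5-exo, and the very electron-rich carbinol must be oxidised without ionising.

**16 from 14 and 15.**
- Cut: C4–C4a.
- Reason: a Friedel–Crafts or Fries acetylation needs Lewis acids that the acetal and the silyl ether cannot bear, and it could also strike C6. A phenoxide-delivered C1 unit can reach only the ortho carbon.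
- Gain: the position of ring C is fixed by the one free hydroxyl.
- Demand: since C8 is blocked, C4a must be the only ortho position, which it is.

**14 from 8 and 9.**
- Cut: C8–C8a, C6–C7 and C4a–C8a, which dissolves ring A.
- Reason: the hindered biaryl bond becomes a plain aryl–alkyne bond, and the axis gains its ortho groups only as the ring grows around it. The three oxygens arrive in three different forms.
- Gain: one ring and the whole 6/8 problem are removed, leaving a four-membered and an open-chain partner.
- Demand: alkyne and ketene must combine in a single orientation, under conditions free of acid.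

**8 from 5.**
- Cut: the C7–O bond and the O–Si bond.
- Reason: a terminal alkyne is the simplest source of an ynolate.
- Gain: a stable, easily made arylacetylene.
- Demand: oxygen transfer to an aryl acetylide, silylation on oxygen, and no free silyl triflate left to attack the dioxolane.

**5 from 4, 4 from 2 and 3, 2 from 1.**
- Cut: the Si–C bond, the E2–C8 aryl–alkyne bond and the two acetal C–O bonds.
- Reason: ring E is bought with bromine, aldehyde and methoxy group already in the correct 1,2,4 relationship.
- Gain: commercial materials only.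
- Demand: the acetal goes on first so that all organometallic steps are safe.

## Other disconnections considered

**Alternative 1:**
- *Cut.* The cut runs through ring E. Removing E3–E4 and E5–E6 gives two components. One is the 2-pyrone methyl 4-[5,7-bis(benzyloxy)-4'-methoxyflavon-8-yl]-2-oxo-2H-pyran-5-carboxylate A1, in which pyrone C4 is E2 and C5 is E1. The other is the ketene acetal 1,1-dimethoxyethene A2.
- *Forward key step.* Heating A1 with A2 would start an inverse-electron-demand Diels–Alder reaction, the methylene carbon of A2 bonding to pyrone C6. Decarboxylative cycloreversion and loss of one alkoxy group would then aromatise the adduct to methyl 2-[5,7-bis(benzyloxy)-4'-methoxyflavon-8-yl]-4-methoxybenzoate A3.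
- *In favour.* The orientation (methoxy para to the ester) follows a well-understood polarity match, so on regiochemical security this plan equals the chosen one. The first flavone enters intact and carries only benzyl groups, so convergence and the final deprotection are better than in the chosen plan.
- *Against.* The cycloaddition does not make the C8–E2 bond. That bond must already exist in A1, so a hindered cross-coupling at C8 and a C8-selective functionalisation of a flavone are still required. The central problem is moved rather than solved. The bulky, electron-rich flavonyl group on C4 should also slow the cycloaddition, and A2 is hydrolytically delicate.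
- *Step economy.* E1 emerges as a hindered ester, which needs saponification, O-acylation, Baker–Venkataraman shift and cyclodehydration. From the acetal the chosen plan needs only unmasking, condensation and oxidative cyclisation. Overall step economy should be similar.

**Alternative 2:**
- *Cut.* E1–E6 and E4–E5 are cut, which leads to the coumarin methyl [5,7-bis(benzyloxy)-2-oxo-2H-chromen-4-yl]acetate A4 and methyl acrylate A5.
- *Forward key step.* The extended enolate of A4 would have to attack A5 through coumarin C3 (E1). The resulting ester enolate (E5) would then close on the acetate carbonyl (E4) in a Dieckmann step. The product is methyl 1,3-bis(benzyloxy)-9-hydroxy-6-oxo-7,10-dihydro-6H-benzo[c]chromene-8-carboxylate A6.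
- *In favour.* The inputs are very cheap. The C8–E2 bond stems from a Pechmann condensation, so the crowded bond is again made before it is crowded, which equals the chosen plan. The lactone ties the E1 carbon to one of the two oxygens beside C8 and thereby marks it, much as the free hydroxyl of 14 does.
- *Against.* The enolate has two nucleophilic sites, and the exocyclic carbon (E3) is the more usual one in Michael additions, so the required E1–E6 bond is mechanistically doubtful. A6 carries a surplus ester on E5 and is not yet aromatic. Decarboxylation, dehydrogenation and O-methylation are therefore three corrective steps without skeletal gain. The benzannulation, by contrast, delivers ring A at the correct oxidation level with no surplus atom.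
- *Step economy.* Both pyranone rings would still have to be built, one of them by opening a hindered lactone with a ketone enolate. The sequence should be longer by several steps.

**Alternative 3:**
- *Cut.* C8–E2 and the bond from E1 to its one-carbon substituent are cut together. The precursors are 3-chloro-2-iodo-5-methoxyphenyl 4-chlorobenzenesulfonate A7 and 2,4,6-tris(methoxymethoxy)phenylmagnesium bromide A9.
- *Forward key step.* Halogen–magnesium exchange on A7 and loss of the sulfonate would give 3-chloro-5-methoxybenzyne A8. A9 would add at E2, because the chlorine on E6 stabilises the carbanion developing at E1. Carboxylation of the new arylmagnesium centre would give 2-chloro-4-methoxy-6-[2,4,6-tris(methoxymethoxy)phenyl]benzoic acid A10.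
- *In favour.* Two skeletal bonds on adjacent carbons form in one flask without a transition metal. The symmetric nucleophile removes the 6/8 question. In the number of steps to the biaryl this plan is better than the chosen one.
- *Against.* No ring is closed. A9 is a doubly ortho-substituted nucleophile that must intercept a short-lived aryne in competition with the exchange reagent. The chlorine is a pure auxiliary and costs a reductive step. The three ring A oxygens come out identical, so the differentiation that the benzannulation provides directly would have to be created afterwards.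
- *Step economy.* The acid is flanked on both sides and sits at an oxidation level that calls for the longer Baker–Venkataraman sequence. A7 needs an iodination between two substituents. The total should be equal to or longer than the chosen route.

Key step: step 5

Assumption: the structure of 30 defines no sense for the C8–E2 axis, so the route builds it without axial control (racemic if the axis is configurationally stable).

Remark on the chemistry: ring opening of 9 places the ethoxy group on the vinyl carbon bonded to the ketene, so 10 is a (1-ethoxyvinyl)ketene, 3-ethoxybuta-1,3-dien-1-one.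

## Steps

Step 1
Reactants: 1 2-bromo-4-methoxybenzaldehyde
Product: 2 2-(2-bromo-4-methoxyphenyl)-1,3-dioxolane
Conditions: HOCH2CH2OH, p-TsOH·H2O (cat.), toluene, reflux, Dean–Stark; Et3N quench
Reagents that add atoms: ethylene glycol, OCCO
Why: Acid-catalysed acetalisation driven by azeotropic removal of water. The dioxolane shields the future C2'' carbon from the organometallic steps, and every operation up to step 11 is neutral or basic, so it should last.

Step 2
Reactants: 2 2-(2-bromo-4-methoxyphenyl)-1,3-dioxolane; 3 trimethylsilylacetylene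
Product: 4 {[2-(1,3-dioxolan-2-yl)-5-methoxyphenyl]ethynyl}trimethylsilane
Conditions: PdCl2(PPh3)2 (cat.), CuI (cat.), Et3N, 70 °C
Reagents that add atoms: none
Why: Sonogashira coupling of an aryl bromide with a silyl-capped acetylene; zerovalent palladium inserts into the only C–Br bond, and the basic medium suits the acetal. This forms the E2–C8 bond while it is still unhindered.

Step 3
Reactants: 4 {[2-(1,3-dioxolan-2-yl)-5-methoxyphenyl]ethynyl}trimethylsilane
Product: 5 2-(2-ethynyl-4-methoxyphenyl)-1,3-dioxolane
Conditions: K2CO3 (0.2 equiv), MeOH, rt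
Reagents that add atoms: none
Why: Base-catalysed methanolysis (protodesilylation) of an alkynylsilane; no other group in 4 responds to methoxide.

Step 4
Reactants: 5 2-(2-ethynyl-4-methoxyphenyl)-1,3-dioxolane
Product: 8 2-[4-methoxy-2-(triisopropylsiloxyethynyl)phenyl]-1,3-dioxolane, via lithium acetylide 6 (not isolated), via lithium ynolate 7 (not isolated)
Conditions: n-BuLi, THF, −78 °C; t-BuOOLi (from t-BuOOH, LiHMDS, THF, −78 °C), −78 to 0 °C; TIPSOTf (1.05 equiv), −78 to 0 °C; Et3N-deactivated silica
Reagents that add atoms: tert-butyl hydroperoxide, CC(C)(C)OO; triisopropylsilyl trifluoromethanesulfonate, CC(C)[Si](C(C)C)(C(C)C)OS(=O)(=O)C(F)(F)F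
Why: Electrophilic oxygenation of a lithium acetylide by lithium tert-butyl peroxide gives the ynolate, and a bulky silyl triflate caps ynolates on oxygen rather than carbon. The lithium tert-butoxide formed alongside scavenges any excess triflate, so the dioxolane should not meet a free Lewis acid.

Step 5
Reactants: 8 2-[4-methoxy-2-(triisopropylsiloxyethynyl)phenyl]-1,3-dioxolane; 9 3-ethoxycyclobut-2-en-1-one
Product: 14 2-[2-(1,3-dioxolan-2-yl)-5-methoxyphenyl]-5-ethoxy-3-(triisopropylsiloxy)phenol, via vinylketene 10 (not isolated), via vinylcyclobutenone 11 (not isolated), via dienylketene 12 (not isolated), via cyclohexadienone 13 (not isolated)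
Conditions: 9 (1.5 equiv, added in portions), toluene, 80 °C then 110 °C, sealed vessel, Ar, base-washed glass
Reagents that add atoms: none
Why: The reaction type is the Danheiser benzannulation, the known union of cyclobutenones with trialkylsiloxyalkynes to give resorcinol monosilyl ethers. Heat opens 9 by four-electron electrocyclic cleavage of its C1–C4 bond to the (1-ethoxyvinyl)ketene 10. In 8 the oxygen lone pair makes the aryl-bearing carbon the nucleophile, so it attacks the ketene carbonyl carbon (bond C8–C8a) while the siloxy-bearing carbon closes on the ketene alpha carbon (bond C6–C7), giving 11 by a regiospecific (2+2) cycloaddition. 11 reopens in a second, reversible four-electron step to 12, and only the isomer with the ketene and ethoxyvinyl arms cis can continue. Ring A closes by six-electron electrocyclisation of 12 (bond C4a–C8a) to dienone 13, whose enolisation to phenol 14 makes the cascade irreversible. No stereocentre is kept: the sp3 carbon of 11 vanishes on ring opening and the new C8–E2 axis forms without control. The only selectivity needed is the mutual orientation of alkyne and ketene; the polarisation of the ynol ether secures it and places ring E between the free C8a hydroxyl and the C7 silyl ether, with the ethoxy group on C5. The medium is neutral and aprotic, so acetal, silyl ether and ynol ether should persist, and portionwise addition of 9 keeps the ketene dilute enough to disfavour its dimerisation and the acylation of 14.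

Step 6
Reactants: 14 2-[2-(1,3-dioxolan-2-yl)-5-methoxyphenyl]-5-ethoxy-3-(triisopropylsiloxy)phenol; 15 paraformaldehyde
Product: 16 3-[2-(1,3-dioxolan-2-yl)-5-methoxyphenyl]-6-ethoxy-2-hydroxy-4-(triisopropylsiloxy)benzaldehyde
Conditions: MgCl2 (anhydrous), Et3N, (CH2O)n, MeCN, reflux; cold NaH2PO4 buffer
Reagents that add atoms: none
Why: Magnesium-mediated ortho-formylation of phenols (Casnati–Skattebøl): formaldehyde bound to the magnesium phenoxide is delivered only to an ortho carbon, and a second formaldehyde accepts hydride. C8 is blocked, so C4a is the sole site and C6 cannot compete; the mild basic medium suits acetal and silyl ether.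

Step 7
Reactants: 16 3-[2-(1,3-dioxolan-2-yl)-5-methoxyphenyl]-6-ethoxy-2-hydroxy-4-(triisopropylsiloxy)benzaldehyde; 17 1-ethynyl-4-methoxybenzene
Product: 19 2-[2-(1,3-dioxolan-2-yl)-5-methoxyphenyl]-5-ethoxy-6-[1-hydroxy-3-(4-methoxyphenyl)prop-2-yn-1-yl]-3-(triisopropylsiloxy)phenol, via lithium arylacetylide 18 (not isolated)
Conditions: 17 (2.5 equiv), n-BuLi (2.4 equiv), THF, −78 °C; then 16, −78 to 0 °C; pH 7 buffer; used crude
Reagents that add atoms: none
Why: 1,2-Addition of a lithium acetylide to a salicylaldehyde; the first equivalent deprotonates the phenol and the excess adds to the carbonyl, forming C3–C4. The carbinol centre arises without control (racemic) and is erased in step 8.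

Step 8
Reactants: 19 2-[2-(1,3-dioxolan-2-yl)-5-methoxyphenyl]-5-ethoxy-6-[1-hydroxy-3-(4-methoxyphenyl)prop-2-yn-1-yl]-3-(triisopropylsiloxy)phenol
Product: 20 1-{3-[2-(1,3-dioxolan-2-yl)-5-methoxyphenyl]-6-ethoxy-2-hydroxy-4-(triisopropylsiloxy)phenyl}-3-(4-methoxyphenyl)prop-2-yn-1-one
Conditions: MnO2 (activated, excess), CH2Cl2, rt
Reagents that add atoms: none
Why: Heterogeneous MnO2 oxidation of a doubly activated (benzylic and propargylic) alcohol. The neutral surface reagent avoids acid, which would ionise this electron-rich carbinol, and the hindered phenol becomes hydrogen-bonded to the new ketone.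

Step 9
Reactants: 20 1-{3-[2-(1,3-dioxolan-2-yl)-5-methoxyphenyl]-6-ethoxy-2-hydroxy-4-(triisopropylsiloxy)phenyl}-3-(4-methoxyphenyl)prop-2-yn-1-one
Product: 22 8-[2-(1,3-dioxolan-2-yl)-5-methoxyphenyl]-5-ethoxy-2-(4-methoxyphenyl)-7-(triisopropylsiloxy)-4H-chromen-4-one, via enaminone 21 (not isolated)
Conditions: Et2NH, EtOH, 60 °C
Reagents that add atoms: none
Why: Amine-mediated cyclisation of an o-hydroxyaryl ynone: aza-Michael addition converts the alkyne into enaminone 21, and the C8a hydroxyl then displaces the amine at the beta carbon by addition–elimination. Because oxygen can bond only to that carbon, ring C closes in the 6-endo sense and the 5-exo (aurone) path is shut; any partial desilylation converges in step 10.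

Step 10
Reactants: 22 8-[2-(1,3-dioxolan-2-yl)-5-methoxyphenyl]-5-ethoxy-2-(4-methoxyphenyl)-7-(triisopropylsiloxy)-4H-chromen-4-one
Product: 23 7-(benzyloxy)-8-[2-(1,3-dioxolan-2-yl)-5-methoxyphenyl]-5-ethoxy-2-(4-methoxyphenyl)-4H-chromen-4-one
Conditions: CsF, BnBr, DMF, rt
Reagents that add atoms: benzyl bromide, BrCc1ccccc1
Why: Fluoride desilylation of an aryl silyl ether with in situ Williamson benzylation of the released caesium phenoxide. O7 is the only oxygen that can be freed at this stage, so the exchange is unambiguous.

Step 11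
Reactants: 23 7-(benzyloxy)-8-[2-(1,3-dioxolan-2-yl)-5-methoxyphenyl]-5-ethoxy-2-(4-methoxyphenyl)-4H-chromen-4-one
Product: 24 2-[7-(benzyloxy)-5-ethoxy-2-(4-methoxyphenyl)-4-oxo-4H-chromen-8-yl]-4-methoxybenzaldehyde
Conditions: 1 M HCl, THF, rt
Reagents that add atoms: water, O
Why: Acid hydrolysis of an acetal, fast here because the para methoxy group stabilises the oxocarbenium ion. With O7 and O8a both blocked, the aldehyde cannot collapse to a lactol.

Step 12
Reactants: 25 2,4,6-trihydroxyacetophenone
Product: 26 1-[2,4-bis(benzyloxy)-6-hydroxyphenyl]ethan-1-one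
Conditions: BnBr (2.1 equiv), K2CO3, DMF, rt to 50 °C
Reagents that add atoms: benzyl bromide, BrCc1ccccc1
Why: Williamson etherification with chelation-based selectivity: the hydroxyl hydrogen-bonded to the acetyl group is the least reactive. The symmetry of 25 makes it irrelevant which ortho hydroxyl stays free.

Step 13
Reactants: 24 2-[7-(benzyloxy)-5-ethoxy-2-(4-methoxyphenyl)-4-oxo-4H-chromen-8-yl]-4-methoxybenzaldehyde; 26 1-[2,4-bis(benzyloxy)-6-hydroxyphenyl]ethan-1-one
Product: 27 (E)-1-[2,4-bis(benzyloxy)-6-hydroxyphenyl]-3-{2-[7-(benzyloxy)-5-ethoxy-2-(4-methoxyphenyl)-4-oxo-4H-chromen-8-yl]-4-methoxyphenyl}prop-2-en-1-one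
Conditions: KOH (50% aq.), EtOH–THF, rt
Reagents that add atoms: none
Why: Claisen–Schmidt condensation of a non-enolisable aldehyde with a 2-hydroxyacetophenone; E1cB dehydration gives the conjugated E-enone. The electron-rich 5,7-dialkoxy ring C is a poor acceptor for hydroxide, and any reversible opening would reclose under the acidic conditions of step 14.

Step 14
Reactants: 27 (E)-1-[2,4-bis(benzyloxy)-6-hydroxyphenyl]-3-{2-[7-(benzyloxy)-5-ethoxy-2-(4-methoxyphenyl)-4-oxo-4H-chromen-8-yl]-4-methoxyphenyl}prop-2-en-1-one
Product: 29 7-(benzyloxy)-8-{2-[5,7-bis(benzyloxy)-4-oxo-4H-chromen-2-yl]-5-methoxyphenyl}-5-ethoxy-2-(4-methoxyphenyl)-4H-chromen-4-one, via flavanone 28 (not isolated)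
Conditions: I2 (cat.), DMSO, 120 °C
Reagents that add atoms: none
Why: Iodine/DMSO oxidative cyclisation of a 2'-hydroxychalcone: oxa-Michael closure gives 28, alpha-iodination and loss of HI install the C2''–C3'' double bond, and DMSO reoxidises HI. The C2'' centre of 28 forms without control and is erased; the benzyl group on O7 prevents competing attack on the enone.

Step 15
Reactants: 29 7-(benzyloxy)-8-{2-[5,7-bis(benzyloxy)-4-oxo-4H-chromen-2-yl]-5-methoxyphenyl}-5-ethoxy-2-(4-methoxyphenyl)-4H-chromen-4-one
Product: 30 8-[2-(5,7-dihydroxy-4-oxo-4H-chromen-2-yl)-5-methoxyphenyl]-5,7-dihydroxy-2-(4-methoxyphenyl)-4H-chromen-4-one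
Conditions: BCl3 (excess), C6HMe5, CH2Cl2, −78 °C to rt; H2O
Reagents that add atoms: none
Why: Lewis acid ether cleavage: BCl3 ionises aryl benzyl ethers at low temperature, with pentamethylbenzene trapping the benzyl cation. On warming it removes the peri ethyl group through the six-membered chelate with the C4 carbonyl. The two methyl ethers have neither benzylic assistance nor a chelating neighbour and should remain.

## Compound list

1 | 2-bromo-4-methoxybenzaldehyde | COc1ccc(C=O)c(Br)c1 | starting material
2 | 2-(2-bromo-4-methoxyphenyl)-1,3-dioxolane | COc1ccc(C2OCCO2)c(Br)c1 | intermediate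
3 | trimethylsilylacetylene | C#C[Si](C)(C)C | starting material
4 | {[2-(1,3-dioxolan-2-yl)-5-methoxyphenyl]ethynyl}trimethylsilane | COc1ccc(C2OCCO2)c(C#C[Si](C)(C)C)c1 | intermediate
5 | 2-(2-ethynyl-4-methoxyphenyl)-1,3-dioxolane | COc1ccc(C2OCCO2)c(C#C)c1 | intermediate
6 | lithium [2-(1,3-dioxolan-2-yl)-5-methoxyphenyl]acetylide | COc1ccc(C2OCCO2)c(C#C[Li])c1 | intermediate
7 | lithium 2-[2-(1,3-dioxolan-2-yl)-5-methoxyphenyl]ethynolate | COc1ccc(C2OCCO2)c(C#CO[Li])c1 | intermediate
8 | 2-[4-methoxy-2-(triisopropylsiloxyethynyl)phenyl]-1,3-dioxolane | COc1ccc(C2OCCO2)c(C#CO[Si](C(C)C)(C(C)C)C(C)C)c1 | intermediate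
9 | 3-ethoxycyclobut-2-en-1-one | CCOC1=CC(=O)C1 | starting material
10 | 3-ethoxybuta-1,3-dien-1-one | C=C(OCC)C=C=O | intermediate
11 | 2-[2-(1,3-dioxolan-2-yl)-5-methoxyphenyl]-4-(1-ethoxyethenyl)-3-(triisopropylsiloxy)cyclobut-2-en-1-one (racemic) | C=C(OCC)C1C(=O)C(c2cc(OC)ccc2C2OCCO2)=C1O[Si](C(C)C)(C(C)C)C(C)C | intermediate
12 | 2-[2-(1,3-dioxolan-2-yl)-5-methoxyphenyl]-5-ethoxy-3-(triisopropylsiloxy)hexa-1,3,5-trien-1-one, ketene and ethoxyvinyl arms cis | O=C=C(c1cc(OC)ccc1C1OCCO1)/C(O[Si](C(C)C)(C(C)C)C(C)C)=C\C(=C)OCC | intermediate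
13 | 2-[2-(1,3-dioxolan-2-yl)-5-methoxyphenyl]-5-ethoxy-3-(triisopropylsiloxy)cyclohexa-2,4-dien-1-one | CCOC1=CC(O[Si](C(C)C)(C(C)C)C(C)C)=C(c2cc(OC)ccc2C2OCCO2)C(=O)C1 | intermediate
14 | 2-[2-(1,3-dioxolan-2-yl)-5-methoxyphenyl]-5-ethoxy-3-(triisopropylsiloxy)phenol | CCOc1cc(O)c(-c2cc(OC)ccc2C2OCCO2)c(O[Si](C(C)C)(C(C)C)C(C)C)c1 | intermediate
15 | paraformaldehyde (formaldehyde source) | C=O | starting material
16 | 3-[2-(1,3-dioxolan-2-yl)-5-methoxyphenyl]-6-ethoxy-2-hydroxy-4-(triisopropylsiloxy)benzaldehyde | CCOc1cc(O[Si](C(C)C)(C(C)C)C(C)C)c(-c2cc(OC)ccc2C2OCCO2)c(O)c1C=O | intermediate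
17 | 1-ethynyl-4-methoxybenzene | C#Cc1ccc(OC)cc1 | starting material
18 | lithium (4-methoxyphenyl)acetylide | [Li]C#Cc1ccc(OC)cc1 | intermediate
19 | 2-[2-(1,3-dioxolan-2-yl)-5-methoxyphenyl]-5-ethoxy-6-[1-hydroxy-3-(4-methoxyphenyl)prop-2-yn-1-yl]-3-(triisopropylsiloxy)phenol (racemic carbinol) | CCOc1cc(O[Si](C(C)C)(C(C)C)C(C)C)c(-c2cc(OC)ccc2C2OCCO2)c(O)c1C(O)C#Cc1ccc(OC)cc1 | intermediate
20 | 1-{3-[2-(1,3-dioxolan-2-yl)-5-methoxyphenyl]-6-ethoxy-2-hydroxy-4-(triisopropylsiloxy)phenyl}-3-(4-methoxyphenyl)prop-2-yn-1-one | CCOc1cc(O[Si](C(C)C)(C(C)C)C(C)C)c(-c2cc(OC)ccc2C2OCCO2)c(O)c1C(=O)C#Cc1ccc(OC)cc1 | intermediate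
21 | (E)-3-(diethylamino)-1-{3-[2-(1,3-dioxolan-2-yl)-5-methoxyphenyl]-6-ethoxy-2-hydroxy-4-(triisopropylsiloxy)phenyl}-3-(4-methoxyphenyl)prop-2-en-1-one | CCOc1cc(O[Si](C(C)C)(C(C)C)C(C)C)c(-c2cc(OC)ccc2C2OCCO2)c(O)c1C(=O)/C=C(/N(CC)CC)c1ccc(OC)cc1 | intermediate
22 | 8-[2-(1,3-dioxolan-2-yl)-5-methoxyphenyl]-5-ethoxy-2-(4-methoxyphenyl)-7-(triisopropylsiloxy)-4H-chromen-4-one | CCOc1cc(O[Si](C(C)C)(C(C)C)C(C)C)c(-c2cc(OC)ccc2C2OCCO2)c2oc(-c3ccc(OC)cc3)cc(=O)c12 | intermediate
23 | 7-(benzyloxy)-8-[2-(1,3-dioxolan-2-yl)-5-methoxyphenyl]-5-ethoxy-2-(4-methoxyphenyl)-4H-chromen-4-one | CCOc1cc(OCc2ccccc2)c(-c2cc(OC)ccc2C2OCCO2)c2oc(-c3ccc(OC)cc3)cc(=O)c12 | intermediate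
24 | 2-[7-(benzyloxy)-5-ethoxy-2-(4-methoxyphenyl)-4-oxo-4H-chromen-8-yl]-4-methoxybenzaldehyde | CCOc1cc(OCc2ccccc2)c(-c2cc(OC)ccc2C=O)c2oc(-c3ccc(OC)cc3)cc(=O)c12 | intermediate
25 | 2,4,6-trihydroxyacetophenone | CC(=O)c1c(O)cc(O)cc1O | starting material
26 | 1-[2,4-bis(benzyloxy)-6-hydroxyphenyl]ethan-1-one | CC(=O)c1c(O)cc(OCc2ccccc2)cc1OCc1ccccc1 | intermediate
27 | (E)-1-[2,4-bis(benzyloxy)-6-hydroxyphenyl]-3-{2-[7-(benzyloxy)-5-ethoxy-2-(4-methoxyphenyl)-4-oxo-4H-chromen-8-yl]-4-methoxyphenyl}prop-2-en-1-one | CCOc1cc(OCc2ccccc2)c(-c2cc(OC)ccc2/C=C/C(=O)c2c(O)cc(OCc3ccccc3)cc2OCc2ccccc2)c2oc(-c3ccc(OC)cc3)cc(=O)c12 | intermediate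
28 | 5,7-bis(benzyloxy)-2-{2-[7-(benzyloxy)-5-ethoxy-2-(4-methoxyphenyl)-4-oxo-4H-chromen-8-yl]-4-methoxyphenyl}chroman-4-one (racemic at C2'') | CCOc1cc(OCc2ccccc2)c(-c2cc(OC)ccc2C2CC(=O)c3c(OCc4ccccc4)cc(OCc4ccccc4)cc3O2)c2oc(-c3ccc(OC)cc3)cc(=O)c12 | intermediate
29 | 7-(benzyloxy)-8-{2-[5,7-bis(benzyloxy)-4-oxo-4H-chromen-2-yl]-5-methoxyphenyl}-5-ethoxy-2-(4-methoxyphenyl)-4H-chromen-4-one | CCOc1cc(OCc2ccccc2)c(-c2cc(OC)ccc2-c2cc(=O)c3c(OCc4ccccc4)cc(OCc4ccccc4)cc3o2)c2oc(-c3ccc(OC)cc3)cc(=O)c12 | intermediate
30 | 8-[2-(5,7-dihydroxy-4-oxo-4H-chromen-2-yl)-5-methoxyphenyl]-5,7-dihydroxy-2-(4-methoxyphenyl)-4H-chromen-4-one (CNP0394081.0) | COc1ccc(-c2cc(=O)c3c(O)cc(O)c(-c4cc(OC)ccc4-c4cc(=O)c5c(O)cc(O)cc5o4)c3o2)cc1 | target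

## Step count and least certain steps

Total step count: 15. Longest linear sequence: 14 (steps 1 to 11 and 13 to 15). Step 12 is the only side branch.

**Step 5 (key step).**
What may go wrong:
- The donor-substituted four-membered ring may open slowly, so that self-condensation of the ketene outruns its capture.
- The ortho-substituted aryl group may retard the (2+2) union.
- The cascade may stall before the second ring opening.
- The product phenol may be acylated by surplus ketene, or may exchange with the neighbouring acetal on long heating.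

Fallback: a cross-coupling route that sets out from 2 and returns at 23.
- Bromine–lithium exchange on 2 (n-BuLi, THF, −78 °C), borylation with B(OiPr)3 and a mild buffered work-up would give [2-(1,3-dioxolan-2-yl)-5-methoxyphenyl]boronic acid F1.
- Commercial acacetin F2 would be benzylated at its non-chelated hydroxyl (BnBr, K2CO3, acetone) to 7-(benzyloxy)-5-hydroxy-2-(4-methoxyphenyl)-4H-chromen-4-one F3.
- F3 would be ethylated at O5 (EtI, K2CO3, DMF, 60 °C) to 7-(benzyloxy)-5-ethoxy-2-(4-methoxyphenyl)-4H-chromen-4-one F4.
- Iodination (NIS, CF3CO2H cat., MeCN) at C8, the position that 5,7-dialkoxyflavones favour, would give 7-(benzyloxy)-5-ethoxy-8-iodo-2-(4-methoxyphenyl)-4H-chromen-4-one F5.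
- A Suzuki–Miyaura coupling of F1 with F5 (Pd(OAc)2, SPhos, K3PO4, toluene–water, 100 °C) would form C8–E2 and give 23.

**Step 4.**
What may go wrong:
- Oxygen transfer to the less nucleophilic aryl acetylide may be incomplete.
- Silylation may occur on carbon.
- Unconsumed silyl triflate may open the dioxolane.
- The ynol ether may hydrolyse during chromatography.

Fallback: an ester homologation that sets out from 2 and returns at 7, and hence 8.
- Bromine–lithium exchange on 2 and quenching with ethyl chloroformate would give ethyl 2-(1,3-dioxolan-2-yl)-5-methoxybenzoate F6.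
- The one-flask Kowalski sequence follows: LiCHBr2 from CH2Br2 and LiTMP, then n-BuLi, −78 °C to rt. It would induce aryl migration to the same ynolate 7.
- 7 is capped with TIPSOTf as before.

**Step 6.**
What may go wrong:
- Formaldehyde transfer may be slow in the crowded magnesium phenoxide.
- The silyl ether or the acetal may erode on prolonged heating with MgCl2.
- The product may react further with formaldehyde.

Fallback: a carbonylative annulation that sets out from 14 and returns at 22, bypassing steps 6 to 9.
- Iodination with NIS in CH2Cl2 at low temperature, with the bulky silyl ether shielding C6, would give 2-[2-(1,3-dioxolan-2-yl)-5-methoxyphenyl]-5-ethoxy-6-iodo-3-(triisopropylsiloxy)phenol F7.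
- The palladium-catalysed carbonylative annulation of this o-iodophenol with 17 (PdCl2(dppf), CO 1 atm, Et2NH, 60 °C) would give 22 directly.

**Step 13.**
What may go wrong:
- Condensation at an electron-rich aldehyde with a large ortho substituent may be sluggish.
- Hydroxide may open ring C over long reaction times.
- The aldehyde may disproportionate.

Fallback: an acyl-transfer route that sets out from 24 and returns at 29, also bypassing step 14.
- Pinnick oxidation (NaClO2, NaH2PO4, 2-methyl-2-butene) would give 2-[7-(benzyloxy)-5-ethoxy-2-(4-methoxyphenyl)-4-oxo-4H-chromen-8-yl]-4-methoxybenzoic acid F8.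
- Acylation of 26, through the acid chloride ((COCl)2, DMF cat.; then pyridine, DMAP), would give the aryl ester 2-acetyl-3,5-bis(benzyloxy)phenyl 2-[7-(benzyloxy)-5-ethoxy-2-(4-methoxyphenyl)-4-oxo-4H-chromen-8-yl]-4-methoxybenzoate F9.
- A Baker–Venkataraman shift (LiHMDS, THF, −78 °C to rt) would give 1-[2,4-bis(benzyloxy)-6-hydroxyphenyl]-3-{2-[7-(benzyloxy)-5-ethoxy-2-(4-methoxyphenyl)-4-oxo-4H-chromen-8-yl]-4-methoxyphenyl}propane-1,3-dione F10.
- Cyclodehydration (p-TsOH, toluene, reflux) would close ring F to 29.

**Step 15.**
What may go wrong: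
- Removal of the ethyl group may be incomplete at temperatures that are safe for the methyl ethers.
- The methyl ethers may erode if the reaction is forced.
- Benzyl cations that escape the scavenger may alkylate the phloroglucinol rings.

Fallback: two orthogonal operations that set out from 29 and return at 30.
- Hydrogenolysis (H2, Pd/C, THF–MeOH) removes the three benzyl groups without any Lewis acid. It would give 8-[2-(5,7-dihydroxy-4-oxo-4H-chromen-2-yl)-5-methoxyphenyl]-5-ethoxy-7-hydroxy-2-(4-methoxyphenyl)-4H-chromen-4-one F11.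
- The single remaining peri ether is then cleaved by chelation-assisted dealkylation with AlCl3 in MeCN at reflux, giving 30.

## Further compounds

F1 | step 5 | [2-(1,3-dioxolan-2-yl)-5-methoxyphenyl]boronic acid | COc1ccc(C2OCCO2)c(B(O)O)c1
F2 | step 5 | acacetin, 5,7-dihydroxy-2-(4-methoxyphenyl)-4H-chromen-4-one | COc1ccc(-c2cc(=O)c3c(O)cc(O)cc3o2)cc1
F3 | step 5 | 7-(benzyloxy)-5-hydroxy-2-(4-methoxyphenyl)-4H-chromen-4-one | COc1ccc(-c2cc(=O)c3c(O)cc(OCc4ccccc4)cc3o2)cc1
F4 | step 5 | 7-(benzyloxy)-5-ethoxy-2-(4-methoxyphenyl)-4H-chromen-4-one | CCOc1cc(OCc2ccccc2)cc2oc(-c3ccc(OC)cc3)cc(=O)c12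
F5 | step 5 | 7-(benzyloxy)-5-ethoxy-8-iodo-2-(4-methoxyphenyl)-4H-chromen-4-one | CCOc1cc(OCc2ccccc2)c(I)c2oc(-c3ccc(OC)cc3)cc(=O)c12
F6 | step 4 | ethyl 2-(1,3-dioxolan-2-yl)-5-methoxybenzoate | CCOC(=O)c1cc(OC)ccc1C1OCCO1
F7 | step 6 | 2-[2-(1,3-dioxolan-2-yl)-5-methoxyphenyl]-5-ethoxy-6-iodo-3-(triisopropylsiloxy)phenol | CCOc1cc(O[Si](C(C)C)(C(C)C)C(C)C)c(-c2cc(OC)ccc2C2OCCO2)c(O)c1I
F8 | step 13 | 2-[7-(benzyloxy)-5-ethoxy-2-(4-methoxyphenyl)-4-oxo-4H-chromen-8-yl]-4-methoxybenzoic acid | CCOc1cc(OCc2ccccc2)c(-c2cc(OC)ccc2C(=O)O)c2oc(-c3ccc(OC)cc3)cc(=O)c12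
F9 | step 13 | 2-acetyl-3,5-bis(benzyloxy)phenyl 2-[7-(benzyloxy)-5-ethoxy-2-(4-methoxyphenyl)-4-oxo-4H-chromen-8-yl]-4-methoxybenzoate | CCOc1cc(OCc2ccccc2)c(-c2cc(OC)ccc2C(=O)Oc2cc(OCc3ccccc3)cc(OCc3ccccc3)c2C(C)=O)c2oc(-c3ccc(OC)cc3)cc(=O)c12
F10 | step 13 | 1-[2,4-bis(benzyloxy)-6-hydroxyphenyl]-3-{2-[7-(benzyloxy)-5-ethoxy-2-(4-methoxyphenyl)-4-oxo-4H-chromen-8-yl]-4-methoxyphenyl}propane-1,3-dione | CCOc1cc(OCc2ccccc2)c(-c2cc(OC)ccc2C(=O)CC(=O)c2c(O)cc(OCc3ccccc3)cc2OCc2ccccc2)c2oc(-c3ccc(OC)cc3)cc(=O)c12
F11 | step 15 | 8-[2-(5,7-dihydroxy-4-oxo-4H-chromen-2-yl)-5-methoxyphenyl]-5-ethoxy-7-hydroxy-2-(4-methoxyphenyl)-4H-chromen-4-one | CCOc1cc(O)c(-c2cc(OC)ccc2-c2cc(=O)c3c(O)cc(O)cc3o2)c2oc(-c3ccc(OC)cc3)cc(=O)c12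
A1 | alternative 1 | methyl 4-[5,7-bis(benzyloxy)-4'-methoxyflavon-8-yl]-2-oxo-2H-pyran-5-carboxylate | COC(=O)c1coc(=O)cc1-c1c(OCc2ccccc2)cc(OCc2ccccc2)c2c(=O)cc(-c3ccc(OC)cc3)oc12
A2 | alternative 1 | 1,1-dimethoxyethene | C=C(OC)OC
A3 | alternative 1 | methyl 2-[5,7-bis(benzyloxy)-4'-methoxyflavon-8-yl]-4-methoxybenzoate | COc1ccc(-c2cc(=O)c3c(OCc4ccccc4)cc(OCc4ccccc4)c(-c4cc(OC)ccc4C(=O)OC)c3o2)cc1
A4 | alternative 2 | methyl [5,7-bis(benzyloxy)-2-oxo-2H-chromen-4-yl]acetate | COC(=O)Cc1cc(=O)oc2cc(OCc3ccccc3)cc(OCc3ccccc3)c12
A5 | alternative 2 | methyl acrylate | C=CC(=O)OC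
A6 | alternative 2 | methyl 1,3-bis(benzyloxy)-9-hydroxy-6-oxo-7,10-dihydro-6H-benzo[c]chromene-8-carboxylate | COC(=O)C1=C(O)Cc2c(C1)c(=O)oc1cc(OCc3ccccc3)cc(OCc3ccccc3)c21
A7 | alternative 3 | 3-chloro-2-iodo-5-methoxyphenyl 4-chlorobenzenesulfonate | COc1cc(Cl)c(I)c(OS(=O)(=O)c2ccc(Cl)cc2)c1
A8 | alternative 3 | 3-chloro-5-methoxybenzyne | COC1=CC#CC(Cl)=C1
A9 | alternative 3 | 2,4,6-tris(methoxymethoxy)phenylmagnesium bromide | COCOc1cc(OCOC)c([Mg]Br)c(OCOC)c1
A10 | alternative 3 | 2-chloro-4-methoxy-6-[2,4,6-tris(methoxymethoxy)phenyl]benzoic acid | COCOc1cc(OCOC)c(-c2cc(OC)cc(Cl)c2C(=O)O)c(OCOC)c1
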